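The numbers in the tables were computed with constants of no real substance; the scatter is artificial.

- Product was what I counted first, in mM rather than in percent. The ochre run held near 4.32 mM from 6.00 min on, and the green run stood at 14.7 mM at 6.00 min, its curve still rising but bending.

| flask | starting material | reagent | capture agent | free catalyst | temperature | remark | time |
|---|---|---|---|---|---|---|---|
| ochre | 13 mM | 20 mM | 1 mM | 20 µM | 32 °C | run made earlier |  |
| green | 30 mM | 20 mM | 1 mM | 20 µM | 60 °C | run made earlier |  |
| delta | 20 mM | 20.0 mM | 1.00 mM | 20 µM | 45 °C |  | 30 min |
| epsilon | 20 mM | 20.0 mM | 1.00 mM | 20 µM | 20 °C |  | 30 min |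
| alpha | 20 mM | 20.0 mM | 1.00 mM | 20 µM | 70 °C |  | 30 min |

| run | time / min | product / % | catalyst intermediate A / % | trapped intermediate / % | starting material / % |
|---|---|---|---|---|---|
| ochre | 3.00 | 30 | 1 | 1 | 70 |
| ochre | 6.00 | 33 | 1 | 2 | 66 |
| ochre | 12.0 | 34 | 0 | 0 | 67 |
| ochre | 15.0 | 30 | 0 | 0 | 66 |
| ochre | 20.0 | 36 | 0 | 0 | 68 |
| green | 0.417 | 19 | 0 | 2 | 78 |
| green | 0.667 | 28 | 0 | 0 | 72 |
| green | 1.00 | 33 | 0 | 1 | 67 |
| green | 1.50 | 37 | 0 | 0 | 64 |
| green | 3.00 | 42 | 0 | 0 | 58 |
| green | 6.00 | 49 | 0 | 0 | 53 |

(standard deviation of a reading: 1.5 percentage points)



1. which of these there is most of at the end, counted by the starting material in it, delta (trapped intermediate / product / catalyst intermediate A / starting material)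
2. which of these there is most of at the end, counted by the starting material in it, epsilon (trapped intermediate / product / catalyst intermediate A / starting material)
3. which of these there is most of at the end, counted by the starting material in it, alpha (trapped intermediate / product / catalyst intermediate A / starting material)
4. final amount of the leader among these, as a percentage of the starting material charged, in delta
5. final amount of the leader among these, as a percentage of the starting material charged, in epsilon
6. final amount of the leader among these, as a percentage of the starting material charged, in alpha

- The first instants: free catalyst turned over fast. The green run had already made 285 product per catalyst at 0.417 min. The catalyst forms themselves stayed invisible, since the ochre charge of catalyst is 0.154 % of its starting material, less than the scatter of 1.5 percentage points.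
- The middle: I supposed that one catalyst form either released product or met capture agent. Then, with P the product, V the trapped catalyst and Q the capture agent, dP/dV is N, the ratio of release rate to capture rate, a selectivity factor.
- Q barely moved, because the catalyst charge is 2.00 % of it. Capture was thus pseudo-first-order, and dP/dV integrates in closed form to P = N·C, with C the catalyst charged.
- The end: once the catalyst is trapped, product stands. So N is the turnover capacity, and the ochre readings gave 216 at 32 °C, the last green reading, taken while product was still rising, 735 at 60 °C, with the same Q and C.
- An Arrhenius line through these two readings has a slope of 37.0 kJ mol⁻¹, the difference between the two activation energies.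
- My reckoning: at 45 °C the turnover capacity, product made per catalyst charged before capture, is 392, so delta keeps 60.8 % of its starting material. Epsilon has N = 119 and keeps 88.1 %.
- Alpha has N = 1080, and N·C = 21.7 mM is more than the 20 mM charged, so I expected product close to the full charge.
- The forecast said starting material at 53 % for delta, starting material at 67 % for epsilon and product at 88 % for alpha, “giving fractional conversion independent of starting material”.
- The flasks gave starting material at 60.5 % in delta, starting material at 87.6 % in epsilon and product at 98.8 % in alpha. Delta's product still stands at 39.4 % after 300 min, with the trapped intermediate holding 100 % of the catalyst at 30.0 min. There N·C = 7.84 mM, beside 7.90 mM of by-product. In the scheme, N is the rate of the step from catalyst intermediate D to free catalyst + product over the rate of the capture of catalyst intermediate D.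

    catalyst intermediate C → catalyst intermediate D (k = 15.0 s⁻¹, Ea = 58.0 kJ mol⁻¹)
    reagent + catalyst intermediate A ⇌ catalyst intermediate B (K = 7.10 L mol⁻¹, k = 620 L mol⁻¹ s⁻¹, Ea = 42.0 kJ mol⁻¹, ΔH = 7.00 kJ mol⁻¹)
    catalyst intermediate D → free catalyst + product (k = 11.0 s⁻¹, Ea = 73.0 kJ mol⁻¹)
    capture agent + catalyst intermediate D → trapped intermediate (k = 90.0 L mol⁻¹ s⁻¹, Ea = 37.0 kJ mol⁻¹)
    starting material + free catalyst → catalyst intermediate A (k = 560 L mol⁻¹ s⁻¹, Ea = 41.0 kJ mol⁻¹)
    catalyst intermediate B ⇌ by-product + catalyst intermediate C (K = 0.0540 M, k = 17.0 s⁻¹, Ea = 67.0 kJ mol⁻¹, ΔH = −41.0 kJ mol⁻¹)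
    (constants at 20 °C)

- A neighbour of delta has 50 mM of starting material at the same temperature, capture agent and catalyst, so N carries over and gives 15.7 % product. The computed flask gives 15.8 %.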